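(The numbers of this flask are assumed; the result is computed.)

Coupling partner is conserved: besides the free partner, each side product holds two; each target, idle adduct, intermediate B and intermediate C holds one; each intermediate A holds none.

    substrate → intermediate A (k1 = 0.378 /min)
    substrate + coupling partner → intermediate B (k2 = 1.01 /M/min)
    coupling partner + intermediate A ⇌ intermediate C (K3 = 2.79 /M, k3 = 2.23 /M/min)
    coupling partner + intermediate B → side product (k4 = 7.32 /M/min)
    intermediate C → target (k5 = 0.226 /min)
    substrate + target ⇌ idle adduct, settled at all times (K6 = 77.3 /M)

common to all: substrate 0.50 M; time 80 min
- north-east: coupling partner 0.400 M
- south-west: coupling partner 0.800 M
- south: coupling partner 1.60 M

- in percentages every species weighs as the substrate in it: one idle adduct counts as two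
- for target the idle adduct is counted in
- in an amount of target, one idle adduct counts as one target
- run time (north-east): 80 min

1. which of these there is most of at the end, counted by the substrate in it, north-east (side product / target / intermediate C / intermediate B / intermediate A)
2. which of these there is most of at the end, counted by the substrate in it, south-west (side product / target / intermediate C / intermediate B / intermediate A)
3. which of these there is most of at the end, counted by the substrate in it, south (side product / target / intermediate C / intermediate B / intermediate A)
4. final amount of the leader among these, as a percentage of the substrate charged, in north-east
5. final amount of the leader among these, as a percentage of the substrate charged, in south-west
6. final amount of the leader among these, as a percentage of the substrate charged, in south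

**The choice.** I had to choose the partner charge for the next run, and I wanted target.

**The zero.** Substrate moves on by the first step or the second, leaving aside what the idle adduct holds reversibly, and intermediate B has one exit, to side product. I took the even split as the zero of my scale. The even-split level, the partner concentration at which those two steps use substrate equally, is the first rate constant over the second, c_even = 0.374 M. The share of substrate taking the second step, the road to side product, is then s = c/(c + c_even).

**The reckoning.** The partner falls as substrate goes. So I put the charged c(coupling partner) into s, subtracted s times c(substrate) to get a mean level, and put that back. The mean levels were 0.142 M in north-east, 0.459 M in south-west and 1.19 M in south. That gave s = 55.1% in south-west and 76.1% in south, with side product and side product leading.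

**The demand.** Full conversion asks for c(substrate) times one plus s. In north-east that was 0.637 M, more than the 0.400 M charged, so I reckoned the partner the limiting reagent there. The balance then left intermediate A in the lead at 47.5%. South-west asked for 0.776 M, less than its 0.800 M. My target figures were 25.1% in north-east, 44.9% in south-west and 23.9% in south. I chose the south-west charge, since its figure was the highest of these.

**The forecast.** It named intermediate A at 50% in north-east, side product at 51% in south-west and side product at 74% in south, the same leaders as mine. Its ground was side product forming “at a cost of two partners per substrate”.

**The flasks.** North-east ended with intermediate A at 51.2%, south-west with side product at 53.6%, and south with side product at 75.7%. South-west held 42.8% target, more than either other flask. The partner remaining in south-west after 80.0 min, 6.0% of the charge, was 0.0480 M, below c_even, with 0.023% of the substrate left. For a further flask like south, with 2.7 M of partner, I reckoned a mean level of 2.26 M, which put s at 85.8%. That flask gave 85.7% side product.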